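(The runs come from a simulation from invented constants, noise included.)

You cannot exchange more starting complex than the incoming ligand pays for, since each exchange takes one. Epsilon, delta and gamma differ in their charge of scavenger, and they share one ligand ceiling, the charged c(incoming ligand) over the charged c(starting complex): 70.0%. In these three flasks incoming ligand is the limiting reagent.

| flask | starting complex | incoming ligand | scavenger | remark | time |
|---|---|---|---|---|---|
| north-west | 13 mM | 14 mM | 30 mM | run made earlier |  |
| south-east | 20 mM | 7 mM | 30 mM | run made earlier |  |
| epsilon | 20 mM | 14.0 mM | 30.0 mM |  | 3.0 d |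
| delta | 20 mM | 14.0 mM | 60.0 mM |  | 3.0 d |
| gamma | 20 mM | 14.0 mM | 120 mM |  | 3.0 d |

| run | time / h | starting complex / % | complex with one exchanged / % |
|---|---|---|---|
| north-west | 2.00 | 88.0 | 11.1 |
| north-west | 3.00 | 84.3 | 14.0 |
| north-west | 6.00 | 72.0 | 25.2 |
| north-west | 10.0 | 61.3 | 36.8 |
| north-west | 15.0 | 52.9 | 47.0 |
| north-west | 25.0 | 38.5 | 58.2 |
| south-east | 2.00 | 94.2 | 6.9 |
| south-east | 3.00 | 91.5 | 7.8 |
| south-east | 6.00 | 87.2 | 12.6 |
| south-east | 10.0 | 81.7 | 19.2 |
| south-east | 15.0 | 78.0 | 22.0 |
| south-east | 25.0 | 71.8 | 26.7 |

(readings scatter by 1 percentage point)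

- part of the starting complex that has reacted at the end, epsilon
- part of the starting complex that has reacted at the end, delta
- part of the starting complex that has reacted at the end, gamma
- what raising the concentration of scavenger from its lowest to its highest value here does to the part of the starting complex that has reacted (changes below 5 percentage points count as none) (it falls / it rises / no change)

How near the ceiling do you get? Solve both ends and join. My reckoning takes a second-order law, with one ligand per exchange and no way back. The ratio of free ligand to free complex then decays exponentially, from the charged ratio at the start toward zero late on, and that one curve joins the ends. The last north-west reading, with its scatter, gives that decay a time of about 38.6 h at the epsilon charges. Starting that ratio at the ceiling and running it for 3.0 d, my own reckoning gives 66.4% reacted. No earlier run varies the scavenger, so anything said about it is a guess.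

The forecast, a little below mine, gives 65%, 65% and 65%, with no change as the trend: “More scavenger should then change little”.

The flasks give 61.4%, 61.4% and 61.4%, so the trend is no change, a change of 0.0065 percentage points.

    starting complex + incoming ligand ⇌ leaving ligand + complex with one exchanged (K = 130, k = 0.00170 L mol⁻¹ s⁻¹)
    complex with one exchanged + incoming ligand ⇌ leaving ligand + complex with two exchanged (K = 3.30, k = 1.80 × 10⁻⁴ L mol⁻¹ s⁻¹)
    complex with two exchanged + incoming ligand ⇌ leaving ligand + complex with three exchanged (K = 1.60, k = 0.00120 L mol⁻¹ s⁻¹)
    leaving ligand + incoming ligand ⇌ idle adduct, settled at all times (K = 91.0 L mol⁻¹)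
    scavenger + leaving ligand → scavenged by-product (k = 0.0700 L mol⁻¹ s⁻¹)
    incoming ligand → decomposed reagent (k = 1.00 × 10⁻⁶ s⁻¹)
    incoming ligand ⇌ dormant form (K = 0.380, k = 3.00 × 10⁻⁴ s⁻¹)

In epsilon, at the charges, leaving ligand has a half-life of 0.092 h on its path to the scavenger, far shorter than the 0.34 d of starting complex on the forward exchange path alone. Epsilon ends 8.6 points under its ceiling, with 1.7% of its incoming ligand left. A neighbour of gamma with 5.6 mM of incoming ligand has a ceiling of 28.0% and reaches 26.5%. Gamma itself moves by 5 points at 12.7 mM or 15.4 mM of incoming ligand.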